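**Retrosynthetic overview**

1. Resorcinol 1 + acetic acid 2 ⇒ ketone 3 (aryl–acyl bond); p-cresol 4 ⇒ aldehyde 5 (benzylic C–H oxidation); 3 + 5 ⇒ chalcone 6 (Cα=Cβ aldol disconnection).
2. Key disconnection: the C3–C3′ bond of the biflavanone is cut together with both O1–C2 bonds, back to two molecules of 6. Forward: phenoxyl radical 7 (spin at Cα) dimerises Cα–Cα′ to bis-quinone methide 8.
3. Ring order: all four benzene rings come ready-made. Both pyranone rings close last and simultaneously, when the two 2′-OH groups of 8 add to the quinone methides to give 9.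
4. Stereochemistry: C3/C3′ come from the radical coupling, C2/C2′ (2,3-trans) from reversible ring closure.

Assumption: the descriptors (2S,3R,2′R,3′S) sit on two constitutionally identical halves, so the target is the achiral meso trans,trans diastereomer; "single enantiomer" is read as "this single diastereomer", and only relative configuration has to be controlled.

**Route**

Step 1
Reactants: 1 resorcinol; 2 acetic acid
Product: 3 2,4-dihydroxyacetophenone
Conditions: ZnCl2 (1.2 equiv), AcOH (neat, excess), 140–150 °C, 20 min; dilute HCl quench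
Reagents that add atoms: none
Why: Nencki reaction (ZnCl2-mediated Friedel–Crafts C-acylation of a phenol by a carboxylic acid); C4 of resorcinol is activated by both OH groups and the chelated ketone product resists a second acylation; no stereocenter.

Step 2
Reactants: 4 p-cresol
Product: 5 4-hydroxybenzaldehyde
Conditions: O2 (1 atm), CoCl2·6H2O (1 mol %), NaOH (3 equiv), MeOH, 60 °C, 8 h; then aq. HCl to pH 3
Reagents that add atoms: dioxygen O=O
Why: Cobalt-catalysed aerobic benzylic oxidation (autoxidation) of the p-cresolate via phenoxyl radical and p-quinone methide, stopping at the aldehyde because its phenoxide is a vinylogous carboxylate that resists further oxidation; no stereocenter.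

Step 3
Reactants: 3 2,4-dihydroxyacetophenone; 5 4-hydroxybenzaldehyde
Product: 6 isoliquiritigenin ((E)-2′,4′,4-trihydroxychalcone)
Conditions: anhydrous HCl (sat.) in EtOH, 0 °C → rt, 24 h; pour into ice-water, filter
Reagents that add atoms: none
Why: Acid-catalysed Claisen–Schmidt (crossed aldol) condensation, which avoids the unreactive polyphenoxides of the basic variant; dehydration gives the conjugated (E)-enone as the thermodynamic geometry, and this 2′,4′-dihydroxy chalcone does not cyclise at room temperature.

Step 4
Reactants: 6 isoliquiritigenin (2 molecules)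
Product: 9 meso-(2S,3R,2′R,3′S)-3,3′-biliquiritigenin (target), via chalcone phenoxyl radical 7 (not isolated), via meso bis-quinone methide 8 (not isolated)
Conditions: Ag2O (0.55 equiv), degassed acetone (0.15 M), Ar, dark, rt, 12 h; filter through Celite; then NaOAc (0.3 equiv), EtOH, 70 °C, 3 h under Ar; SiO2 then RP-18 chromatography to isolate the meso isomer
Reagents that add atoms: none
Why: Proposed new method: Ag2O removes H• from the most oxidisable phenol of 6 (the 4-OH conjugated to the enone; the acyl-substituted and chelated A-ring OH groups have higher O–H bond strengths) to give radical 7 with spin delocalised onto Cα, two radicals combine Cα–Cα′ (8–8′) to bis-quinone methide 8, and each 2′-OH adds 6-exo to its quinone methide (oxa-1,6-addition with rearomatisation) to close both pyranone rings; C3/C3′ are set in the radical–radical coupling without facial bias (meso : dl about 1 : 1), C2/C2′ are set 2,3-trans (both substituents equatorial) by the reversible NaOAc-mediated ring opening and closure, and the meso trans,trans isomer 9 is separated from the racemic C2-symmetric isomer by chromatography; the closest known reaction type is the dehydrogenative 8–8′ phenoxyl-radical dimerisation of 4-hydroxycinnamyl compounds with intramolecular quinone-methide trapping (coniferyl alcohol to pinoresinol, ferulic or sinapic acid to the bis-lactone, 4-hydroxystilbenes to 8–8′ bis-quinone methides).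

**Compound list**

1 | resorcinol | Oc1cccc(O)c1 | starting material
2 | acetic acid | CC(=O)O | starting material
3 | 2,4-dihydroxyacetophenone | CC(=O)c1ccc(O)cc1O | intermediate
4 | p-cresol (4-methylphenol) | Cc1ccc(O)cc1 | starting material
5 | 4-hydroxybenzaldehyde | O=Cc1ccc(O)cc1 | intermediate
6 | isoliquiritigenin, (E)-1-(2,4-dihydroxyphenyl)-3-(4-hydroxyphenyl)prop-2-en-1-one | O=C(/C=C/c1ccc(O)cc1)c1ccc(O)cc1O | intermediate
7 | 4-[(E)-3-(2,4-dihydroxyphenyl)-3-oxoprop-1-enyl]phenoxyl radical | [O]c1ccc(/C=C/C(=O)c2ccc(O)cc2O)cc1 | intermediate (not isolated)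
8 | meso-(2R,3S)-1,4-bis(2,4-dihydroxyphenyl)-2,3-bis[(4-oxocyclohexa-2,5-dien-1-ylidene)methyl]butane-1,4-dione | O=C1C=CC(=C[C@H](C(=O)c2ccc(O)cc2O)[C@@H](C=C2C=CC(=O)C=C2)C(=O)c2ccc(O)cc2O)C=C1 | intermediate (not isolated)
9 | meso-(2S,3R,2′R,3′S)-7,7′-dihydroxy-2,2′-bis(4-hydroxyphenyl)-[3,3′-bichromane]-4,4′-dione (trans,trans-3,3′-biliquiritigenin) | O=C1c2ccc(O)cc2O[C@H](c2ccc(O)cc2)[C@H]1[C@@H]1C(=O)c2ccc(O)cc2O[C@H]1c1ccc(O)cc1 | target

**Totals**

Total step count: 4. Longest linear sequence: 3 steps (1 → 3 → 6 → 9).

**Three steps most likely to fail**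

Step 4 (highest risk). The unblocked phenoxyl radical can also couple Cα to the B-ring ortho carbon (8–5′) or to oxygen (8–O–4′), and the coupling gives meso and dl isomers without preference. A realistic expectation is 10–15 % of isolated 9. Three points work in its favour: the internal 2′-OH traps the 8–8′ adduct irreversibly, the product's 4-alkylphenols are harder to oxidise than the conjugated phenol of 6, and any open-chain dibenzylidene-diketone tautomers are cyclised by the NaOAc stage to the same biflavanones. The dl isomer can be resubmitted to the NaOAc equilibration.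

Fallback, setting out from 4 (with 3) and returning at 9: the ortho positions and the oxygen are shielded with tert-butyl groups so that only Cα–Cα′ coupling remains, which is the known behaviour of 2,6-di-tert-butyl-4-vinylphenols. p-Cresol 4 is alkylated with isobutene (cat. H2SO4, 70 °C) to 2,6-di-tert-butyl-4-methylphenol F1. Br2 (2 equiv) in t-BuOH/H2O oxidises the methyl group to give 3,5-di-tert-butyl-4-hydroxybenzaldehyde F2. HCl/EtOH condensation with 3 gives (E)-3,5-di-tert-butyl-2′,4′,4-trihydroxychalcone F3. Ag2O in CH2Cl2 gives the persistent tetra-tert-butyl bis-quinone methide F4 (meso plus dl). NaOAc/EtOH at 70 °C closes both rings to the tetra-tert-butyl biflavanone F5, whose meso trans,trans isomer is separated. AlCl3 in toluene at 50 °C (retro-Friedel–Crafts transfer of tert-butyl to toluene) then gives 9. This costs two more steps.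

Step 3. Both partners are deactivated polyphenols, and acid may cause partial cyclisation to the flavanone or a sluggish condensation.

Fallback, setting out from 3 and 5 and returning at 6: a protected, base-mediated aldol. Ketone 3 is mono-protected (MOMCl, K2CO3, acetone; the chelated 2-OH stays free) to give 2-hydroxy-4-(methoxymethoxy)acetophenone F6. Aldehyde 5 is protected the same way to give 4-(methoxymethoxy)benzaldehyde F7. KOH in EtOH/H2O at rt (then dilute HCl to pH 6) condenses them to (E)-2′-hydroxy-4,4′-bis(methoxymethoxy)chalcone F8. Brief HCl/MeOH at 50 °C removes both MOM groups to give 6.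

Step 2. The aerobic oxidation can stall at the benzyl ether/alcohol stage, over-oxidise, or give oxidative C–C/C–O coupling of the cresol.

Fallback, setting out from 4 and returning at 5: the phenol is masked and the methyl group is functionalised by radical halogenation instead. Ac2O/pyridine gives 4-methylphenyl acetate F9. NBS (2.2 equiv), AIBN, PhCF3 at reflux (Wohl–Ziegler) gives 4-(dibromomethyl)phenyl acetate F10. Aqueous NaOH at 60 °C followed by HCl hydrolyses both the gem-dibromide and the acetate to give 5.

**Further compounds**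

F1 | step 4 | 2,6-di-tert-butyl-4-methylphenol | Cc1cc(C(C)(C)C)c(O)c(C(C)(C)C)c1
F2 | step 4 | 3,5-di-tert-butyl-4-hydroxybenzaldehyde | O=Cc1cc(C(C)(C)C)c(O)c(C(C)(C)C)c1
F3 | step 4 | (E)-3-(3,5-di-tert-butyl-4-hydroxyphenyl)-1-(2,4-dihydroxyphenyl)prop-2-en-1-one | O=C(/C=C/c1cc(C(C)(C)C)c(O)c(C(C)(C)C)c1)c1ccc(O)cc1O
F4 | step 4 | meso-2,3-bis[(3,5-di-tert-butyl-4-oxocyclohexa-2,5-dien-1-ylidene)methyl]-1,4-bis(2,4-dihydroxyphenyl)butane-1,4-dione | O=C1C(C(C)(C)C)=CC(=C[C@H](C(=O)c2ccc(O)cc2O)[C@@H](C=C2C=C(C(C)(C)C)C(=O)C(C(C)(C)C)=C2)C(=O)c2ccc(O)cc2O)C=C1C(C)(C)C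
F5 | step 4 | meso-(2S,3R,2′R,3′S)-2,2′-bis(3,5-di-tert-butyl-4-hydroxyphenyl)-7,7′-dihydroxy-[3,3′-bichromane]-4,4′-dione | O=C1c2ccc(O)cc2O[C@H](c2cc(C(C)(C)C)c(O)c(C(C)(C)C)c2)[C@H]1[C@@H]1C(=O)c2ccc(O)cc2O[C@H]1c1cc(C(C)(C)C)c(O)c(C(C)(C)C)c1
F6 | step 3 | 2-hydroxy-4-(methoxymethoxy)acetophenone | CC(=O)c1ccc(OCOC)cc1O
F7 | step 3 | 4-(methoxymethoxy)benzaldehyde | COCOc1ccc(C=O)cc1
F8 | step 3 | (E)-1-[2-hydroxy-4-(methoxymethoxy)phenyl]-3-[4-(methoxymethoxy)phenyl]prop-2-en-1-one | COCOc1ccc(/C=C/C(=O)c2ccc(OCOC)cc2O)cc1
F9 | step 2 | 4-methylphenyl acetate | CC(=O)Oc1ccc(C)cc1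
F10 | step 2 | 4-(dibromomethyl)phenyl acetate | CC(=O)Oc1ccc(C(Br)Br)cc1
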